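The earlier runs and the new flask are calculated on assumed constants; scatter was added.

I decided to carry one number through this flask and to let the other steps serve it.

| setting | theta | delta | flask |
|---|---|---|---|
| left-handed substrate | 0.19 M | 0.19 M | 0.19 M |
| right-handed substrate | 0.19 M | 0.19 M | 0.19 M |
| partner | 0.38 M | 0.57 M | 0.760 M |
| precatalyst | 95 µM | 95 µM | 95 µM |
| remark | run made earlier | run made earlier |  |
| time |  |  | 15 h |

| run | time / h | left-handed product / % | right-handed product / % |
|---|---|---|---|
| theta | 1.00 | 8.9 | 4.0 |
| theta | 1.33 | 11.2 | 6.2 |
| theta | 2.00 | 15.4 | 9.0 |
| theta | 3.00 | 20.4 | 11.9 |
| theta | 5.00 | 26.6 | 16.1 |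
| theta | 8.00 | 34.9 | 20.7 |
| theta | 12.0 | 38.2 | 25.5 |
| delta | 1.00 | 13.4 | 6.8 |
| delta | 1.33 | 16.0 | 9.2 |
| delta | 2.00 | 22.1 | 12.3 |
| delta | 3.00 | 27.8 | 16.1 |
| delta | 5.00 | 35.0 | 22.1 |
| delta | 8.00 | 42.3 | 28.0 |
| delta | 12.0 | 46.0 | 34.8 |

(scatter of a reading: 0.5 percentage points)

- left-handed product and right-handed product together, in percent of the left-handed substrate and right-handed substrate charged together, at 15 h
- excess of left-handed product over right-handed product in the product at 15 h
- whether the exchange between left-handed substrate and right-handed substrate keeps pace with the reaction: how far the product's excess at 15 h gets from its value without exchange to its value with instant exchange (above 80% keeps pace, below 20% hardly takes part, else lags behind)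

- partner is single-handed; left-handed substrate and right-handed substrate are mirror images of each other, charged as a racemate, each of them at the stated concentration
- the earlier runs were read with a standard deviation of 0.5 percentage points
- what may be going on: partner + left-handed substrate -> left-handed product; partner + precatalyst -> racemization catalyst + spent reagent; partner + right-handed substrate -> right-handed product; left-handed substrate + racemization catalyst <-> right-handed substrate + racemization catalyst; racemization catalyst -> spent catalyst
- an excess is the difference of the two amounts in percent of their sum
- an excess is below zero if the other one leads
- the handed part of partner does not stay in what it makes, so the products of the two hands are mirror images too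

The delta run at 12.0 h gave s = 2.12, where s, the selectivity factor, is the logarithm of the left-handed substrate's remaining fraction divided by that of the right-handed substrate's. At 2.00 h it read 2.07. Without exchange, the left-handed fraction equals the right-handed fraction raised to s. Exchange refilling the left-handed substrate lowers that reading, and it did not fall, so I expected the excess to stay far from its instant-exchange value of 35.9%, below the 20% mark.

Time, by hand, lets the slower hand catch up, so the excess falls: in the delta run it went from 28.5% to 13.9%. More partner should do the same sooner, and at 12.0 h the delta excess was lower than the theta excess of 19.9%. Precatalyst stood at 95 µM in both runs and at 95 µM in the flask.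

For the flask, I read 0.280 /M/h for the right-handed substrate from the delta run. c(partner) is its excess over the substrates, 0.380 M here, plus the remaining substrate. Holding partner at that excess gave a yield of 88.2%. Going round once more, I added the delta run's remaining substrate, 0.165 M on average over its 12.0 h. That left a right-handed fraction of 11.7%, a yield of 93.6% and an excess of 5.67%.

The forecast, judging that “exchange is negligible”, gave 92.5%, 6.5% and hardly takes part. Its yield is lower than mine and its excess higher.

The flask gave 92.6% and 6.61%, and the exchange hardly takes part, at 0.97% of the way.

    partner + left-handed substrate → left-handed product (k = 0.567 /M/h)
    partner + precatalyst → racemization catalyst + spent reagent (k = 0.0153 /M/h)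
    partner + right-handed substrate → right-handed product (k = 0.274 /M/h)
    left-handed substrate + racemization catalyst ⇌ right-handed substrate + racemization catalyst, rate k4*[racemization catalyst]*[left-handed substrate] forward; the back reaction follows from the equilibrium constant (k = 292 /M/h)
    racemization catalyst → spent catalyst (k = 0.00960 /h)

On this flask, s turns the simulated 13% of right-handed substrate into 1.32% of left-handed substrate, against the simulated 1.7%. The neighbour with 1.3 M of partner has an excess of 0.920 M, and the same reckoning gives it a right-handed fraction of 1.21%, a yield of 99.4% and an excess of 0.605%. That neighbour gave 99.1%, and its excess was higher than reckoned, at 1.19%.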